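Amounts first: we read the earlier runs in mM of target, not in percent of a charge that differs from run to run.

| setting | larch | oak | flask |
|---|---|---|---|
| solid substrate | 0.050 M | 0.075 M | 0.10 M |
| gas | 4.1 mM (held) | 4.1 mM (held) | 4.1 mM (held) |
| remark | run made earlier | run made earlier |  |
| time |  |  | 15 min |

| run | time / min | target / % |
|---|---|---|
| larch | 2.50 | 5.7 |
| larch | 5.00 | 16.4 |
| larch | 6.00 | 20.6 |
| larch | 10.0 | 36.8 |
| oak | 1.00 | 0.3 |
| oak | 3.00 | 5.2 |
| oak | 6.00 | 13.6 |
| oak | 10.0 | 24.0 |

(readings scatter by 0.3 percentage points)

- given per volume of solution although it is solid: solid substrate
- at the start none of the gas is in solution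
- at the start none of the solid substrate is in solution

- summer: doubling the dissolution coefficient of the solid substrate, all else as stated
- spring: doubling the saturation concentration of gas, all else as stated
- dusk: doubling the solubility of the solid substrate, all else as stated
- dawn: doubling the transfer coefficient of the gas, all else as stated

* amount of target at 15 min, in percent of the solid substrate charged
* the change that raises the amount of target at 15 min, in percent of the solid substrate charged most ("none" if none brings more than 2 percentage points) (summer / spring / dusk / dawn / none)
* amount of target at 15 min, in percent of the solid substrate charged, after dusk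

At 6.00 min the larch run holds 10.3 mM of target and the oak run 10.2 mM; at 10.0 min they hold 18.4 mM and 18.0 mM. At these two charges the target reads as zero order in solid substrate, so we carry the shared slope, the mM of target gained per minute between those readings: 1.99 mM min⁻¹. Continued from the mean at 10.0 min, 18.2 mM, it gives the flask 28.1 mM at 15 min.

Might the flask's solid substrate run out? That amount is less than the charge of 0.10 M, so the line may stand. But the slope sags: the larch run reads 2.13 mM min⁻¹ early, around 6.58 mM of target, more than the shared slope around 14.2 mM. With 0.3 percentage points on each reading, this sag is a reading and no proof.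

We put the first answer back in: the last stretch averages 23.2 mM of target, so the same sag gives 1.82 mM min⁻¹ there and 27.3 mM in the flask, or 27.3%. This is our number, below the forecast.

The forecast says 27.8% (26.5% to 29%), picks dusk, and puts that change at 45% (30% to 54%), granting “These runs cannot cleanly separate them”. We have no slope for the changes and take its choice.

The flask gives 26.0%; dusk is best, adding 14 points and reaching 39.8%, less than the forecast. At 15.0 min the flask holds 8.52% isomer of the product, against 2.07% at 7.50 min. Between those times its target rose by 1.67 mM min⁻¹, less than the shared slope.

    target ⇌ isomer of the product (K = 1.40, k = 8.60 × 10⁻⁴ s⁻¹)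
    dissolved substrate + partner → target (k = 1.40 M⁻¹ s⁻¹)
    dissolved substrate + target → side product (k = 0.0410 M⁻¹ s⁻¹)
    gas ⇌ partner, rate k4*(csat - [partner]) (kL = 0.0790 s⁻¹)
    solid substrate ⇌ dissolved substrate, rate k5*(cs5 - [dissolved substrate]) while solid is left; crystals form when [dissolved substrate] > cs5 (solubility = 0.0750 M, k = 9.20 × 10⁻⁴ s⁻¹)

With 0.025 M of solid substrate, the same line gives 28.1 mM at 15 min, more than the charge, so it cannot stand there. The computed flask gives 58.0%, with 0% solid substrate and 2.02% dissolved substrate left.

Readings and results were generated by integration for an exercise, noise included.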